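**Retrosynthetic overview**

1. The succinimide comes last: Evans syn-aldol at C12–C13 with an (R)-oxazolidinone 3-cyanopropanoyl imide, then nitrile hydration and N-acyl transfer. The C12 aldehyde comes from a C11 aldehyde by one-carbon homologation.
2. Key disconnection: ring B is cut [3+3] at C5–C10 and C7–C8, which also opens ring A. The precursor is an acyclic chain in which the masked C6 ketone (a dioxolane, nucleophilic first at C5 and then at C7) faces a 2-ethynyl enal (C10 electrophilic, C11 formyl, C8≡C17 alkyne).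
3. Enabling feature: in ring B the C6 ketone has both α-carbons in the ring (C5 at the A/B fusion, C7 next to C8); the quaternary C10 is β to C11 through C9; and the C8=C17 exocyclic methylene is β,γ to the ketone, which is what a conjugate addition at C10 followed by a Conia-ene closure at C8 leaves behind.
4. The acyclic precursor is joined at C1–C2 by a vinylogous Mukaiyama aldol between an (R)-α-chloroaldehyde (C2–C7, chlorine at C3 from organocatalysis) and a silyl dienol ether (C1, C8–C11, C17, C20). The C2 chloride follows by invertive deoxychlorination.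
5. Ring order: ring A (C5–C10), then ring B (C7–C8) in the same flask, then the succinimide. C3 is set by catalysis; C2, C5, C10 and C9 are relayed from it, and C12/C13 come from the auxiliary.

Key step: step 11

Remark: atom labels C1–C20 in the text are labdane numbers (C17 exocyclic methylene, C18/C19 on C4, C20 on C10). In step 4 the antipode of the 2,5-diphenylpyrrolidine catalyst is taken that delivers the (R)-chloride; (2S,5S) is written, and (2R,5R) serves if the sense is the opposite.

**Route**

Step 1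
Reactants: 1 mesityl oxide (4-methylpent-3-en-2-one); 2 allyltrimethylsilane
Product: 3 4,4-dimethylhept-6-en-2-one
Conditions: TiCl4, CH2Cl2, −78 °C; aqueous work-up
Reagents that add atoms: none
Why: Hosomi–Sakurai conjugate allylation of the TiCl4-activated β,β-disubstituted enone should create the C4 gem-dimethyl quaternary carbon and leave the methyl ketone (C6, C7).

Step 2
Reactants: 3 4,4-dimethylhept-6-en-2-one
Product: 4 2-(2,2-dimethylpent-4-en-1-yl)-2-methyl-1,3-dioxolane
Conditions: ethylene glycol, TsOH (cat.), benzene, reflux, Dean–Stark trap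
Reagents that add atoms: ethylene glycol (OCCO)
Why: Acid-catalysed ketalization with azeotropic removal of water masks the ketone against the amine catalyst and Lewis acids to come and installs the latent enol ether used in step 11.

Step 3
Reactants: 4 2-(2,2-dimethylpent-4-en-1-yl)-2-methyl-1,3-dioxolane
Product: 6 3,3-dimethyl-4-(2-methyl-1,3-dioxolan-2-yl)butanal, via ozonide 5 (not isolated)
Conditions: O3, CH2Cl2, −78 °C; then PPh3, −78 → 23 °C
Reagents that add atoms: ozone ([O-][O+]=O)
Why: Ozonolysis with reductive work-up cleaves the terminal alkene to the C2 aldehyde without touching the ketal.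

Step 4
Reactants: 6 3,3-dimethyl-4-(2-methyl-1,3-dioxolan-2-yl)butanal
Product: 7 (2R)-2-chloro-3,3-dimethyl-4-(2-methyl-1,3-dioxolan-2-yl)butanal
Conditions: N-chlorosuccinimide, (2S,5S)-2,5-diphenylpyrrolidine (10 mol %), CH2Cl2, −20 → 0 °C; used crude
Reagents that add atoms: N-chlorosuccinimide (O=C1CCC(=O)N1Cl)
Why: Organocatalytic enamine α-chlorination, in which the C2-symmetric pyrrolidine shields one enamine face, should set C3 as the (R)-chloride; this is the only stereocentre of the decalin set by a chiral catalyst, and the neopentyl position slows racemization.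

Step 5
Reactants: 8 3-methylbut-2-enal
Product: 10 2-bromo-3-methylbut-2-enal, via dibromide 9 (not isolated)
Conditions: Br2, CH2Cl2, 0 °C; then Et3N, 0 → 23 °C
Reagents that add atoms: bromine (BrBr)
Why: Bromine addition to the enal followed by amine-induced loss of HBr from the acidic α-position should give the α-bromoenal.

Step 6
Reactants: 10 2-bromo-3-methylbut-2-enal; 11 ethynyltrimethylsilane
Product: 12 3-methyl-2-[(trimethylsilyl)ethynyl]but-2-enal
Conditions: PdCl2(PPh3)2 (2 mol %), CuI (4 mol %), i-Pr2NH, THF, 23 °C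
Reagents that add atoms: none
Why: Sonogashira coupling of the electron-poor vinyl bromide installs the future C8≡C17 alkyne on C9.

Step 7
Reactants: 12 3-methyl-2-[(trimethylsilyl)ethynyl]but-2-enal
Product: 13 tert-butyl(dimethyl)({3-methyl-2-[(trimethylsilyl)ethynyl]buta-1,3-dien-1-yl}oxy)silane
Conditions: TBSOTf, Et3N, CH2Cl2, 0 °C
Reagents that add atoms: tert-butyldimethylsilyl trifluoromethanesulfonate (CC(C)(C)[Si](C)(C)OS(=O)(=O)C(F)(F)F)
Why: Soft γ-enolization with O-silylation turns the enal into its 1-silyloxydiene, the vinylogous nucleophile whose terminal CH2 becomes C1.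

Step 8
Reactants: 7 (2R)-2-chloro-3,3-dimethyl-4-(2-methyl-1,3-dioxolan-2-yl)butanal; 13 tert-butyl(dimethyl)({3-methyl-2-[(trimethylsilyl)ethynyl]buta-1,3-dien-1-yl}oxy)silane
Product: 14 (2E,5S,6R)-6-chloro-5-hydroxy-3,7,7-trimethyl-8-(2-methyl-1,3-dioxolan-2-yl)-2-[(trimethylsilyl)ethynyl]oct-2-enal
Conditions: BF3·OEt2, CH2Cl2, −78 °C; aq. NaHCO3
Reagents that add atoms: none
Why: Vinylogous Mukaiyama aldol through an open transition state: the terminal diene carbon adds to the BF3-activated aldehyde, the Cornforth (polar Felkin–Anh) arrangement of the α-chloroaldehyde should give the 1,2-anti chlorohydrin (C2 set from C3), and the s-trans diene should give the 2E enal, whose hydroxyl cannot reach the formyl group (a minor 2Z isomer would close to a lactol and be removed here).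

Step 9
Reactants: 14 (2E,5S,6R)-6-chloro-5-hydroxy-3,7,7-trimethyl-8-(2-methyl-1,3-dioxolan-2-yl)-2-[(trimethylsilyl)ethynyl]oct-2-enal
Product: 15 (2E,5R,6R)-5,6-dichloro-3,7,7-trimethyl-8-(2-methyl-1,3-dioxolan-2-yl)-2-[(trimethylsilyl)ethynyl]oct-2-enal
Conditions: 1-chloro-N,N,2-trimethylprop-1-en-1-amine, CH2Cl2, 0 → 23 °C
Reagents that add atoms: 1-chloro-N,N,2-trimethylprop-1-en-1-amine (CC(C)=C(Cl)N(C)C)
Why: Deoxychlorination through the alkoxy-iminium chloride, with SN2 attack of chloride, should invert C2 and turn the anti-chlorohydrin into the syn-dichloride under neutral conditions that spare the enal, ketal and silylalkyne.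

Step 10
Reactants: 15 (2E,5R,6R)-5,6-dichloro-3,7,7-trimethyl-8-(2-methyl-1,3-dioxolan-2-yl)-2-[(trimethylsilyl)ethynyl]oct-2-enal
Product: 16 (2E,5R,6R)-5,6-dichloro-2-ethynyl-3,7,7-trimethyl-8-(2-methyl-1,3-dioxolan-2-yl)oct-2-enal
Conditions: Bu4NF, AcOH, THF, 0 °C
Reagents that add atoms: none
Why: Buffered fluoride removes the alkynyl silyl group without the base-induced vinylogous loss of HCl that a carbonate/methanol protocol would risk.

Step 11
Reactants: 16 (2E,5R,6R)-5,6-dichloro-2-ethynyl-3,7,7-trimethyl-8-(2-methyl-1,3-dioxolan-2-yl)oct-2-enal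
Product: 19 (2R,3R,5R,9S,10R)-2,3-dichloro-6-oxo-12,13,14,15,16-pentanorlabd-8(17)-en-11-al, via ring A bis(silyl) enol ether 17 (not isolated), via bicyclic bis(silyl) trienol ether 18 (not isolated)
Conditions: TMSOTf (2.2 equiv), 2,6-di-tert-butyl-4-methylpyridine (2.4 equiv), CH2Cl2 (0.01 M), −78 → 0 °C; then [(2-biphenylyl)(t-Bu)2PAu(NCMe)]SbF6 (5 mol %), 0 → 23 °C; then Bu4NF, AcOH, THF, −78 °C; then AcOH/H2O, 0 → 23 °C
Reagents that add atoms: water (O)
Why: Proposed new method: TMSOTf opens the dioxolane to an oxocarbenium ion that the hindered pyridine converts reversibly into the C5=C6 and C6=C7 enol ethers, and it silylates the enal to a 1-silyloxyallyl cation with its charge at C10; only the C5 enol ether reaches C10 through a six-membered chair (6-(enolexo)-exo-trig, Mukaiyama–Michael type closure of ring A), loss of a C7 proton then leaves the transposed C6=C7 enol ether 17, which the monovalent gold catalyst adds to the alkyne at C8 (6-(enolendo)-exo-dig, Conia-ene type closure of ring B, protodeauration by the pyridinium triflate), and buffered fluoride and aqueous acid finally unmask the aldehyde and the ketone. The closest known reactions are the silyl triflate opening of dioxolanes to enol ethers, Mukaiyama–Michael additions to silyl-activated enals and the gold-catalysed carbocyclization of silyl enol ethers onto alkynes; their union as an enol-ether relay across one ketone has no direct precedent. C5 and C10 should be set in the chair in which both chlorines are equatorial (an axial C2–Cl would clash with the axial C4 methyl) and the two large arms at C5 and C10 are trans-diequatorial, which puts the C10 methyl axial and C5–H axial anti to it, that is the trans ring fusion; C9 stays trigonal as the silyl enol ether until the end and is then protonated at the α-carbon of the dienolate from the face opposite the axial C10 methyl. The step needs reaction at C5 and not C7 in the first closure and at C10 and not C11 (six-membered against eight-membered transition states in both cases), and closure of C7 onto C8 and not onto C11; the last is secured by keeping C11 masked as its silyl enol ether under buffered aprotic conditions until ring B is closed, and the geometry of the enal is irrelevant because it is lost in the allyl cation.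

Step 12
Reactants: 19 (2R,3R,5R,9S,10R)-2,3-dichloro-6-oxo-12,13,14,15,16-pentanorlabd-8(17)-en-11-al
Product: 20 (2R,3R,5R,9S,10R)-2,3-dichloro-12-methoxy-13,14,15,16-tetranorlabda-8(17),11-dien-6-one (E/Z mixture)
Conditions: Ph3PCH2OMe Cl, KN(SiMe3)2, THF, 0 °C; then 19, −78 → 0 °C
Reagents that add atoms: (methoxymethyl)triphenylphosphonium chloride (COC[P+](c1ccccc1)(c1ccccc1)c1ccccc1.[Cl-])
Why: Wittig methoxymethylenation at −78 °C should take the aldehyde far faster than the C6 ketone, which is flanked by C5 and shielded by the C4 and C10 methyl groups, and a slight deficit of ylide at low temperature limits deprotonation at C9 and C7.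

Step 13
Reactants: 20 (2R,3R,5R,9S,10R)-2,3-dichloro-12-methoxy-13,14,15,16-tetranorlabda-8(17),11-dien-6-one
Product: 21 (2R,3R,5R,9S,10R)-2,3-dichloro-6-oxo-13,14,15,16-tetranorlabd-8(17)-en-12-al
Conditions: 0.5 M HCl, THF, 0 °C
Reagents that add atoms: water (O)
Why: Mild acid hydrolysis of the enol ether (C-protonation at C11, hemiacetal collapse) unveils the C12 aldehyde, and C9 is no longer α to a carbonyl, so its configuration is now fixed.

Step 14
Reactants: 22 (4R)-4-benzyl-1,3-oxazolidin-2-one; 23 3-cyanopropanoic acid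
Product: 25 4-[(4R)-4-benzyl-2-oxo-1,3-oxazolidin-3-yl]-4-oxobutanenitrile, via mixed pivalic anhydride 24 (not isolated)
Conditions: t-BuCOCl, Et3N, THF, −20 °C; then LiCl, 22, −20 → 23 °C
Reagents that add atoms: none
Why: Standard N-acylation of the oxazolidinone through the mixed pivalic anhydride under LiCl/Et3N conditions gives the aldol partner that already carries C13–C16 and the imide nitrogen as a nitrile.

Step 15
Reactants: 21 (2R,3R,5R,9S,10R)-2,3-dichloro-6-oxo-13,14,15,16-tetranorlabd-8(17)-en-12-al; 25 4-[(4R)-4-benzyl-2-oxo-1,3-oxazolidin-3-yl]-4-oxobutanenitrile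
Product: 27 (12S,13R)-aldol adduct 4-[(4R)-4-benzyl-2-oxo-1,3-oxazolidin-3-yl]-3-[(1S)-1-hydroxy-2-(drimenyl)ethyl]-4-oxobutanenitrile, via Z-boron enolate 26 (not isolated)
Conditions: 25, Bu2BOTf (1.05 equiv), i-Pr2NEt (1.15 equiv), CH2Cl2, −78 → 0 °C; then 21, −78 → 0 °C; pH 7 buffer, MeOH
Reagents that add atoms: none
Why: Evans syn-aldol reaction: the Z-boron enolate reacts through a Zimmerman–Traxler chair, so the (R)-benzyl auxiliary should set C13 (R) and C12 (S) irrespective of the remote ring stereocentres, and the aldehyde is engaged in preference to the hindered C6 ketone.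

Step 16
Reactants: 27 (12S,13R)-aldol adduct
Product: 29 haterumaimide B, via primary amide 28 (not isolated)
Conditions: [PtH{(PMe2O)2H}(PMe2OH)] (5 mol %), EtOH/H2O (4:1), 80 °C; then Yb(OTf)3 (10 mol %), MeCN, 23 → 40 °C
Reagents that add atoms: water (O)
Why: Platinum-catalysed hydration of the nitrile to the primary amide under neutral conditions, then Lewis acid-activated intramolecular N-acyl transfer (5-exo-trig attack of the amide nitrogen on the acyl oxazolidinone), should close the succinimide and expel the auxiliary without base, so the β,γ-unsaturated ketone and the aldol stereocentres are not disturbed.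

**Compound list**

1 | mesityl oxide (4-methylpent-3-en-2-one) | CC(=O)C=C(C)C | starting material
2 | allyltrimethylsilane | C=CC[Si](C)(C)C | starting material
3 | 4,4-dimethylhept-6-en-2-one | CC(=O)CC(C)(C)CC=C | intermediate
4 | 2-(2,2-dimethylpent-4-en-1-yl)-2-methyl-1,3-dioxolane | CC1(CC(C)(C)CC=C)OCCO1 | intermediate
5 | ozonide of 4: 2-[2,2-dimethyl-3-(1,2,4-trioxolan-3-yl)propyl]-2-methyl-1,3-dioxolane | CC1(CC(C)(C)CC2OCOO2)OCCO1 | intermediate
6 | 3,3-dimethyl-4-(2-methyl-1,3-dioxolan-2-yl)butanal | O=CCC(C)(C)CC1(C)OCCO1 | intermediate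
7 | (2R)-2-chloro-3,3-dimethyl-4-(2-methyl-1,3-dioxolan-2-yl)butanal | O=C[C@H](Cl)C(C)(C)CC1(C)OCCO1 | intermediate
8 | 3-methylbut-2-enal | CC(C)=CC=O | starting material
9 | 2,3-dibromo-3-methylbutanal (racemic) | CC(C)(Br)C(Br)C=O | intermediate
10 | 2-bromo-3-methylbut-2-enal | CC(C)=C(Br)C=O | intermediate
11 | ethynyltrimethylsilane | C#C[Si](C)(C)C | starting material
12 | 3-methyl-2-[(trimethylsilyl)ethynyl]but-2-enal | CC(C)=C(C#C[Si](C)(C)C)C=O | intermediate
13 | tert-butyl(dimethyl)({3-methyl-2-[(trimethylsilyl)ethynyl]buta-1,3-dien-1-yl}oxy)silane (enol ether geometry not defined) | C=C(C)C(C#C[Si](C)(C)C)=CO[Si](C)(C)C(C)(C)C | intermediate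
14 | (2E,5S,6R)-6-chloro-5-hydroxy-3,7,7-trimethyl-8-(2-methyl-1,3-dioxolan-2-yl)-2-[(trimethylsilyl)ethynyl]oct-2-enal | O=C/C(C#C[Si](C)(C)C)=C(\C)C[C@H](O)[C@H](Cl)C(C)(C)CC1(C)OCCO1 | intermediate
15 | (2E,5R,6R)-5,6-dichloro-3,7,7-trimethyl-8-(2-methyl-1,3-dioxolan-2-yl)-2-[(trimethylsilyl)ethynyl]oct-2-enal | O=C/C(C#C[Si](C)(C)C)=C(\C)C[C@@H](Cl)[C@H](Cl)C(C)(C)CC1(C)OCCO1 | intermediate
16 | (2E,5R,6R)-5,6-dichloro-2-ethynyl-3,7,7-trimethyl-8-(2-methyl-1,3-dioxolan-2-yl)oct-2-enal | O=C/C(C#C)=C(\C)C[C@@H](Cl)[C@H](Cl)C(C)(C)CC1(C)OCCO1 | intermediate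
17 | ring A bis(silyl) enol ether, (2R,3R,5R,10S): 2,3-dichloro-4,4,10-trimethylcyclohexane with C5 bearing C6(=CH2)OCH2CH2OSiMe3 and C10 bearing C9(C≡CH)=CH–OSiMe3 | C=C(OCCO[Si](C)(C)C)[C@H]1C(C)(C)[C@@H](Cl)[C@H](Cl)C[C@]1(C)C(C#C)=CO[Si](C)(C)C | intermediate
18 | bicyclic bis(silyl) trienol ether, (2R,3R,5R,10S)-2,3-dichloro-6-[2-(trimethylsilyloxy)ethoxy]-11-(trimethylsilyloxy)-12,13,14,15,16-pentanorlabda-6,8(17),9(11)-triene | C=C1C=C(OCCO[Si](C)(C)C)[C@H]2C(C)(C)[C@@H](Cl)[C@H](Cl)C[C@]2(C)C1=CO[Si](C)(C)C | intermediate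
19 | (2R,3R,5R,9S,10R)-2,3-dichloro-6-oxo-12,13,14,15,16-pentanorlabd-8(17)-en-11-al | C=C1CC(=O)[C@H]2C(C)(C)[C@@H](Cl)[C@H](Cl)C[C@]2(C)[C@H]1C=O | intermediate
20 | (2R,3R,5R,9S,10R)-2,3-dichloro-12-methoxy-13,14,15,16-tetranorlabda-8(17),11-dien-6-one (E/Z) | C=C1CC(=O)[C@H]2C(C)(C)[C@@H](Cl)[C@H](Cl)C[C@]2(C)[C@H]1C=COC | intermediate
21 | (2R,3R,5R,9S,10R)-2,3-dichloro-6-oxo-13,14,15,16-tetranorlabd-8(17)-en-12-al | C=C1CC(=O)[C@H]2C(C)(C)[C@@H](Cl)[C@H](Cl)C[C@]2(C)[C@H]1CC=O | intermediate
22 | (4R)-4-benzyl-1,3-oxazolidin-2-one | O=C1N[C@H](Cc2ccccc2)CO1 | starting material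
23 | 3-cyanopropanoic acid | N#CCCC(=O)O | starting material
24 | 3-cyanopropanoic pivalic anhydride | N#CCCC(=O)OC(=O)C(C)(C)C | intermediate
25 | 4-[(4R)-4-benzyl-2-oxo-1,3-oxazolidin-3-yl]-4-oxobutanenitrile | N#CCCC(=O)N1C(=O)OC[C@H]1Cc1ccccc1 | intermediate
26 | Z-dibutylboron enolate of 25 | N#CC/C=C(\OB(CCCC)CCCC)N1C(=O)OC[C@H]1Cc1ccccc1 | intermediate
27 | (12S,13R)-aldol adduct: C13 bears CH2CN and the (4R)-4-benzyl-2-oxo-oxazolidin-3-ylcarbonyl group, C12 bears OH, on the (2R,3R,5R,9S,10R)-2,3-dichloro-6-oxo-labd-8(17)-ene core | C=C1CC(=O)[C@H]2C(C)(C)[C@@H](Cl)[C@H](Cl)C[C@]2(C)[C@H]1C[C@H](O)[C@@H](CC#N)C(=O)N3C(=O)OC[C@H]3Cc3ccccc3 | intermediate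
28 | primary amide of 27 (CH2CONH2 in place of CH2CN), same configuration | C=C1CC(=O)[C@H]2C(C)(C)[C@@H](Cl)[C@H](Cl)C[C@]2(C)[C@H]1C[C@H](O)[C@@H](CC(N)=O)C(=O)N3C(=O)OC[C@H]3Cc3ccccc3 | intermediate
29 | haterumaimide B, (2R,3R,5R,9S,10R,12S,13R) | C=C1CC(=O)[C@H]2C(C)(C)[C@@H](Cl)[C@H](Cl)C[C@]2(C)[C@H]1C[C@H](O)[C@H]1CC(=O)NC1=O | target

**Totals and risks**

Total step count: 16. Longest linear sequence: 12 steps (1–4, 8–13, 15, 16).

Steps most likely to fail:

1. Step 11 (proposed new method). The C9 silyl enol ether may be protonated before ring B has closed; C11 then becomes an oxocarbenium ion or aldehyde that the C7 enol ether captures (aldol-type closure onto C11 instead of C8), and C9 loses its controlled protonation. Closure of ring A with the C9 arm axial would lead into the cis-fused series. Fallback, from 16 back to 19, with the two closures run as separate isolated operations, each of a known type: ring A alone is closed with TBSOTf and 2,6-di-tert-butyl-4-methylpyridine (silyl triflate opening of the dioxolane, intramolecular Mukaiyama–Michael addition), quenched with Et3N and purified on base-washed silica as the ring A bis(tert-butyldimethylsilyl) enol ether F1. In a second flask F1 is cyclized with the same gold catalyst (silyl enol ether–alkyne carbocyclization, Conia-ene type) with 2,6-di-tert-butyl-4-methylpyridinium triflate as the only proton source to the bicyclic bis(tert-butyldimethylsilyl) trienol ether F2. Buffered Bu4NF and then aqueous AcOH return to 19.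

2. Step 8. Facial selectivity at the carbinol carbon (anti against syn) and the geometry of the new tetrasubstituted alkene may be poor with the alkynyl-substituted dienol ether, and BF3 may ionize the dioxolane in competition. Fallback, from 7 back to 15, with the alkyne introduced after the aldol union: 8 is silylated (TBSOTf, Et3N) to the parent dienol ether tert-butyl(dimethyl)[(3-methylbuta-1,3-dien-1-yl)oxy]silane F3, for which E-selective γ-addition is well established. Its BF3-mediated vinylogous Mukaiyama aldol with 7 should give the (2E)-hydroxy enal F4, and deoxychlorination as in step 9 the dichloro enal F5. Bromine addition gives the dibromide F6 and Et3N then the α-bromo enal F7. Sonogashira coupling of F7 with 11 returns to 15, together with its 2Z isomer, which the key step accepts equally.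

3. Step 12. The ylide may deprotonate the doubly activated C9–H or C7–H instead of adding to the hindered aldehyde, with epimerization at C9 or migration of the exocyclic double bond into conjugation. Fallback, from 19 back to 21, with C12 delivered by a rearrangement instead of a basic ylide: Pinnick oxidation (NaClO2, NaH2PO4, 2-methylbut-2-ene) gives the carboxylic acid F8, oxalyl chloride with catalytic DMF the acid chloride F9, and TMSCHN2 the diazoketone F10. Wolff rearrangement (AgO2CPh, catalytic Et3N, EtSH, THF; C9 migrates with retention) gives the S-ethyl thioester F11, and Fukuyama reduction (Et3SiH, Pd/C, acetone) returns to 21.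

Further compounds
F1 | step 11 | ring A bis(tert-butyldimethylsilyl) enol ether, (2R,3R,5R,10S), TBS analogue of 17 | C=C(OCCO[Si](C)(C)C(C)(C)C)[C@H]1C(C)(C)[C@@H](Cl)[C@H](Cl)C[C@]1(C)C(C#C)=CO[Si](C)(C)C(C)(C)C
F2 | step 11 | bicyclic bis(tert-butyldimethylsilyl) trienol ether, (2R,3R,5R,10S), TBS analogue of 18 | C=C1C=C(OCCO[Si](C)(C)C(C)(C)C)[C@H]2C(C)(C)[C@@H](Cl)[C@H](Cl)C[C@]2(C)C1=CO[Si](C)(C)C(C)(C)C
F3 | step 8 | tert-butyl(dimethyl)[(3-methylbuta-1,3-dien-1-yl)oxy]silane | C=C(C)/C=C/O[Si](C)(C)C(C)(C)C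
F4 | step 8 | (2E,5S,6R)-6-chloro-5-hydroxy-3,7,7-trimethyl-8-(2-methyl-1,3-dioxolan-2-yl)oct-2-enal | O=C/C=C(\C)C[C@H](O)[C@H](Cl)C(C)(C)CC1(C)OCCO1
F5 | step 8 | (2E,5R,6R)-5,6-dichloro-3,7,7-trimethyl-8-(2-methyl-1,3-dioxolan-2-yl)oct-2-enal | O=C/C=C(\C)C[C@@H](Cl)[C@H](Cl)C(C)(C)CC1(C)OCCO1
F6 | step 8 | (5R,6R)-2,3-dibromo-5,6-dichloro-3,7,7-trimethyl-8-(2-methyl-1,3-dioxolan-2-yl)octanal (mixture at C2 and C3) | O=CC(Br)C(C)(Br)C[C@@H](Cl)[C@H](Cl)C(C)(C)CC1(C)OCCO1
F7 | step 8 | (5R,6R)-2-bromo-5,6-dichloro-3,7,7-trimethyl-8-(2-methyl-1,3-dioxolan-2-yl)oct-2-enal (E/Z) | O=CC(Br)=C(C)C[C@@H](Cl)[C@H](Cl)C(C)(C)CC1(C)OCCO1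
F8 | step 12 | (2R,3R,5R,9S,10S)-2,3-dichloro-6-oxo-12,13,14,15,16-pentanorlabd-8(17)-en-11-oic acid | C=C1CC(=O)[C@H]2C(C)(C)[C@@H](Cl)[C@H](Cl)C[C@]2(C)[C@H]1C(=O)O
F9 | step 12 | acid chloride of F8 | C=C1CC(=O)[C@H]2C(C)(C)[C@@H](Cl)[C@H](Cl)C[C@]2(C)[C@H]1C(=O)Cl
F10 | step 12 | diazoketone from F9 (C11 carbonyl bearing CH=N2) | C=C1CC(=O)[C@H]2C(C)(C)[C@@H](Cl)[C@H](Cl)C[C@]2(C)[C@H]1C(=O)C=[N+]=[N-]
F11 | step 12 | S-ethyl (2R,3R,5R,9S,10R)-2,3-dichloro-6-oxo-13,14,15,16-tetranorlabd-8(17)-ene-12-thioate | C=C1CC(=O)[C@H]2C(C)(C)[C@@H](Cl)[C@H](Cl)C[C@]2(C)[C@H]1CC(=O)SCC
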